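**Retrosynthetic overview**

1. Target 15 ⇐ 14 by removal of two aryl tosylates. Both arenes are bought ready-made (syringaldehyde 1, dihydroferulic acid 7), so the oxane is the only ring to be built.
2. 14 ⇐ 12: the oxane ring is closed by forming the C4–C5 bond. The 2-alkoxyalkene carbon of 12 adds to its own aldehyde, and the resulting C6 oxocarbenium ion 13 is reduced in the same flask, so C4 and C6 are both set from C2.
3. Enabling feature: in the oxane (O1, C2–aryl, C3, C4–OH, C5, C6–arylethyl) the C4 carbinol is β to C6, the carbon that holds the ring oxygen. This β-hydroxy ether is an aldol retron once C6 is raised to the oxocarbenium (ketone) level; O1–C6(=C5H2) is then the enol ether of a methyl ketone tethered through O1.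
4. 12 ⇐ 9: the enol ether comes from carbonyl methylenation of ester 9 (C5 is the added CH2); 9 ⇐ alcohol 6 + acid 8.
5. 6 ⇐ 2: C2 is set by catalytic asymmetric allylation of aldehyde 2, and the allyl group is cut back to the C3–C4 unit.

Key step: step 10

Remark: ring compounds are numbered as oxanes (O1, C2 aryl-bearing, C4 carbinol, C6 arylethyl-bearing). Both phenols are carried as electron-poor 4-methylbenzenesulfonates (tosylates) on purpose, to suppress benzylic ionisation and arene participation in step 10; this choice is an assumption of the design.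

**Step 1**
Reactants: 1 syringaldehyde (4-hydroxy-3,5-dimethoxybenzaldehyde)
Product: 2 4-formyl-2,6-dimethoxyphenyl 4-methylbenzenesulfonate
Conditions: TsCl, Et3N, DMAP (cat.), CH2Cl2, 0 °C to rt
Reagents that add atoms: 4-methylbenzenesulfonyl chloride, Cc1ccc(S(=O)(=O)Cl)cc1
Why: O-sulfonylation of the phenol, which protects it and makes the aryl ring electron-poor for step 10.

**Step 2**
Reactants: 2 4-formyl-2,6-dimethoxyphenyl 4-methylbenzenesulfonate
Product: 3 4-[(1S)-1-hydroxybut-3-en-1-yl]-2,6-dimethoxyphenyl 4-methylbenzenesulfonate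
Conditions: allylSnBu3, (S)-BINOL (20 mol %), Ti(OiPr)4 (10 mol %), 4 Å MS, CH2Cl2, −20 °C; then aq. NaHCO3
Reagents that add atoms: allyltributylstannane, C=CC[Sn](CCCC)(CCCC)CCCC
Why: Keck asymmetric allylation, in which the (S)-BINOL/Ti(OiPr)4 catalyst should direct allyl transfer to the Si face of the aryl aldehyde and so give the (S)-carbinol that becomes C2.

**Step 3**
Reactants: 3 4-[(1S)-1-hydroxybut-3-en-1-yl]-2,6-dimethoxyphenyl 4-methylbenzenesulfonate
Product: 5 4-[(1S)-1,3-dihydroxypropyl]-2,6-dimethoxyphenyl 4-methylbenzenesulfonate, via hydroxy aldehyde 4 (not isolated)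
Conditions: O3, CH2Cl2/MeOH, −78 °C; then NaBH4, −78 °C to 0 °C
Reagents that add atoms: ozone, [O-][O+]=O
Why: Ozonolysis of the terminal alkene with reductive work-up, the labile β-hydroxy aldehyde being reduced in situ so that the carbinol centre is not touched.

**Step 4**
Reactants: 5 4-[(1S)-1,3-dihydroxypropyl]-2,6-dimethoxyphenyl 4-methylbenzenesulfonate
Product: 6 4-[(1S)-3-{[tert-butyl(dimethyl)silyl]oxy}-1-hydroxypropyl]-2,6-dimethoxyphenyl 4-methylbenzenesulfonate
Conditions: TBSCl (1.05 equiv), imidazole, CH2Cl2, −20 °C to 0 °C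
Reagents that add atoms: tert-butyldimethylsilyl chloride, CC(C)(C)[Si](C)(C)Cl
Why: Silylation should select the primary over the secondary benzylic hydroxyl on steric grounds.

**Step 5**
Reactants: 7 dihydroferulic acid (3-(4-hydroxy-3-methoxyphenyl)propanoic acid)
Product: 8 3-{3-methoxy-4-[(4-methylbenzenesulfonyl)oxy]phenyl}propanoic acid
Conditions: TsCl, aq. NaOH, THF, 0 °C to rt; then aq. HCl
Reagents that add atoms: 4-methylbenzenesulfonyl chloride, Cc1ccc(S(=O)(=O)Cl)cc1
Why: Schotten–Baumann sulfonylation of the phenoxide, any mixed anhydride at the carboxylate being hydrolysed back under the aqueous conditions.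

**Step 6**
Reactants: 6 4-[(1S)-3-{[tert-butyl(dimethyl)silyl]oxy}-1-hydroxypropyl]-2,6-dimethoxyphenyl 4-methylbenzenesulfonate; 8 3-{3-methoxy-4-[(4-methylbenzenesulfonyl)oxy]phenyl}propanoic acid
Product: 9 (1S)-3-{[tert-butyl(dimethyl)silyl]oxy}-1-{3,5-dimethoxy-4-[(4-methylbenzenesulfonyl)oxy]phenyl}propyl 3-{3-methoxy-4-[(4-methylbenzenesulfonyl)oxy]phenyl}propanoate
Conditions: DCC, DMAP (cat.), CH2Cl2, 0 °C to rt
Reagents that add atoms: none
Why: Steglich esterification acylates the secondary alcohol without breaking its C–O bond, so the configuration is retained.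

**Step 7**
Reactants: 9 (1S)-3-{[tert-butyl(dimethyl)silyl]oxy}-1-{3,5-dimethoxy-4-[(4-methylbenzenesulfonyl)oxy]phenyl}propyl 3-{3-methoxy-4-[(4-methylbenzenesulfonyl)oxy]phenyl}propanoate
Product: 10 4-[(1S)-3-{[tert-butyl(dimethyl)silyl]oxy}-1-[(4-{3-methoxy-4-[(4-methylbenzenesulfonyl)oxy]phenyl}but-1-en-2-yl)oxy]propyl]-2,6-dimethoxyphenyl 4-methylbenzenesulfonate
Conditions: Cp2TiMe2 (3 equiv), toluene/THF, 65 °C, dark; filtration through basic alumina
Reagents that add atoms: dimethyltitanocene Cp2TiMe2, [CH3-].[CH3-].[Ti+4].c1cc[cH-]c1.c1cc[cH-]c1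
Why: Petasis methylenation of the ester carbonyl through Cp2Ti=CH2 gives the 2-alkoxyalkene regiospecifically, and the silyl ether and aryl sulfonates should be inert to the titanium carbene.

**Step 8**
Reactants: 10 4-[(1S)-3-{[tert-butyl(dimethyl)silyl]oxy}-1-[(4-{3-methoxy-4-[(4-methylbenzenesulfonyl)oxy]phenyl}but-1-en-2-yl)oxy]propyl]-2,6-dimethoxyphenyl 4-methylbenzenesulfonate
Product: 11 4-[(1S)-3-hydroxy-1-[(4-{3-methoxy-4-[(4-methylbenzenesulfonyl)oxy]phenyl}but-1-en-2-yl)oxy]propyl]-2,6-dimethoxyphenyl 4-methylbenzenesulfonate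
Conditions: TBAF, THF, 0 °C; then water
Reagents that add atoms: none
Why: Fluoride cleaves the silyl ether under basic conditions that the acid-labile enol ether tolerates.

**Step 9**
Reactants: 11 4-[(1S)-3-hydroxy-1-[(4-{3-methoxy-4-[(4-methylbenzenesulfonyl)oxy]phenyl}but-1-en-2-yl)oxy]propyl]-2,6-dimethoxyphenyl 4-methylbenzenesulfonate
Product: 12 4-[(1S)-1-[(4-{3-methoxy-4-[(4-methylbenzenesulfonyl)oxy]phenyl}but-1-en-2-yl)oxy]-3-oxopropyl]-2,6-dimethoxyphenyl 4-methylbenzenesulfonate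
Conditions: Dess–Martin periodinane, pyridine, CH2Cl2, 0 °C; crude aldehyde used at once
Reagents that add atoms: none
Why: Dess–Martin oxidation of the primary alcohol under pyridine-buffered, near-neutral conditions should spare the enol ether and avoid base-induced β-elimination of the enol oxygen.

**Step 10**
Reactants: 12 4-[(1S)-1-[(4-{3-methoxy-4-[(4-methylbenzenesulfonyl)oxy]phenyl}but-1-en-2-yl)oxy]-3-oxopropyl]-2,6-dimethoxyphenyl 4-methylbenzenesulfonate
Product: 14 4-[(2S,4R,6S)-4-hydroxy-6-(2-{3-methoxy-4-[(4-methylbenzenesulfonyl)oxy]phenyl}ethyl)oxan-2-yl]-2,6-dimethoxyphenyl 4-methylbenzenesulfonate, via oxocarbenium zwitterion 13 (not isolated)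
Conditions: BF3·OEt2 (1.5 equiv), Et3SiH (5 equiv), 2,6-di-tert-butyl-4-methylpyridine (0.5 equiv), CH2Cl2 (0.02 M), −78 °C to −40 °C; then aq. NaHCO3
Reagents that add atoms: none
Why: Proposed new method: BF3 activates the aldehyde of 12 and the terminal carbon of the 2-alkoxyalkene (future C5) attacks it in a 6-(enolendo)-exo-trig closure that forms the C4–C5 bond and the oxane ring and leaves the cyclic oxocarbenium ion 13, which triethylsilane reduces in the same flask; the closest known reaction types are the Mukaiyama aldol–Prins cascade, in which alkyl enol ethers add to BF3-activated aldehydes to give β-oxido oxocarbenium ions, and the silane reduction of six-membered oxocarbenium ions used to make 2,6-cis-oxanes and C-glycosides. C4 should be set in a chair-like transition state with the C2 aryl group equatorial and the bulky C=O–BF3 unit pseudo-equatorial, antiperiplanar to the enol ether C=C, which places the new C4–O bond cis to the aryl group. C6 should be set by axial hydride delivery to the half-chair of 13 that keeps both existing substituents pseudo-equatorial, which gives the 2,6-cis, all-equatorial oxane. The step needs ring closure to outrun direct silane reduction of the aldehyde, which the intramolecular and far more nucleophilic enol ether should secure, and it needs the benzylic C2–O1 bond not to ionise at the oxocarbenium stage, which the electron-poor sulfonyloxy-substituted aryl ring should secure. The hindered pyridine base removes adventitious protic acid that would otherwise protonate the enol ether and lead to its uncyclised reduction.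

**Step 11**
Reactants: 14 4-[(2S,4R,6S)-4-hydroxy-6-(2-{3-methoxy-4-[(4-methylbenzenesulfonyl)oxy]phenyl}ethyl)oxan-2-yl]-2,6-dimethoxyphenyl 4-methylbenzenesulfonate
Product: 15 (2S,4R,6S)-2-(4-hydroxy-3,5-dimethoxyphenyl)-6-[2-(4-hydroxy-3-methoxyphenyl)ethyl]oxan-4-ol
Conditions: KOH, MeOH/THF/H2O, 65 °C; then aq. HCl to pH 5
Reagents that add atoms: none
Why: Hydroxide attacks sulfur of both aryl sulfonates (S–O cleavage) and releases the two phenols, while none of the oxane stereocentres is base-labile.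

**Compound list**

1 | syringaldehyde (4-hydroxy-3,5-dimethoxybenzaldehyde) | COc1cc(C=O)cc(OC)c1O | starting material
2 | 4-formyl-2,6-dimethoxyphenyl 4-methylbenzenesulfonate | COc1cc(C=O)cc(OC)c1OS(=O)(=O)c1ccc(C)cc1 | intermediate
3 | 4-[(1S)-1-hydroxybut-3-en-1-yl]-2,6-dimethoxyphenyl 4-methylbenzenesulfonate | C=CC[C@H](O)c1cc(OC)c(OS(=O)(=O)c2ccc(C)cc2)c(OC)c1 | intermediate
4 | 4-[(1S)-1-hydroxy-3-oxopropyl]-2,6-dimethoxyphenyl 4-methylbenzenesulfonate | O=CC[C@H](O)c1cc(OC)c(OS(=O)(=O)c2ccc(C)cc2)c(OC)c1 | intermediate (not isolated)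
5 | 4-[(1S)-1,3-dihydroxypropyl]-2,6-dimethoxyphenyl 4-methylbenzenesulfonate | OCC[C@H](O)c1cc(OC)c(OS(=O)(=O)c2ccc(C)cc2)c(OC)c1 | intermediate
6 | 4-[(1S)-3-{[tert-butyl(dimethyl)silyl]oxy}-1-hydroxypropyl]-2,6-dimethoxyphenyl 4-methylbenzenesulfonate | CC(C)(C)[Si](C)(C)OCC[C@H](O)c1cc(OC)c(OS(=O)(=O)c2ccc(C)cc2)c(OC)c1 | intermediate
7 | dihydroferulic acid (3-(4-hydroxy-3-methoxyphenyl)propanoic acid) | COc1cc(CCC(=O)O)ccc1O | starting material
8 | 3-{3-methoxy-4-[(4-methylbenzenesulfonyl)oxy]phenyl}propanoic acid | COc1cc(CCC(=O)O)ccc1OS(=O)(=O)c1ccc(C)cc1 | intermediate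
9 | (1S)-3-{[tert-butyl(dimethyl)silyl]oxy}-1-{3,5-dimethoxy-4-[(4-methylbenzenesulfonyl)oxy]phenyl}propyl 3-{3-methoxy-4-[(4-methylbenzenesulfonyl)oxy]phenyl}propanoate | CC(C)(C)[Si](C)(C)OCC[C@H](OC(=O)CCc1ccc(OS(=O)(=O)c2ccc(C)cc2)c(OC)c1)c1cc(OC)c(OS(=O)(=O)c2ccc(C)cc2)c(OC)c1 | intermediate
10 | 4-[(1S)-3-{[tert-butyl(dimethyl)silyl]oxy}-1-[(4-{3-methoxy-4-[(4-methylbenzenesulfonyl)oxy]phenyl}but-1-en-2-yl)oxy]propyl]-2,6-dimethoxyphenyl 4-methylbenzenesulfonate | CC(C)(C)[Si](C)(C)OCC[C@H](OC(=C)CCc1ccc(OS(=O)(=O)c2ccc(C)cc2)c(OC)c1)c1cc(OC)c(OS(=O)(=O)c2ccc(C)cc2)c(OC)c1 | intermediate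
11 | 4-[(1S)-3-hydroxy-1-[(4-{3-methoxy-4-[(4-methylbenzenesulfonyl)oxy]phenyl}but-1-en-2-yl)oxy]propyl]-2,6-dimethoxyphenyl 4-methylbenzenesulfonate | OCC[C@H](OC(=C)CCc1ccc(OS(=O)(=O)c2ccc(C)cc2)c(OC)c1)c1cc(OC)c(OS(=O)(=O)c2ccc(C)cc2)c(OC)c1 | intermediate
12 | 4-[(1S)-1-[(4-{3-methoxy-4-[(4-methylbenzenesulfonyl)oxy]phenyl}but-1-en-2-yl)oxy]-3-oxopropyl]-2,6-dimethoxyphenyl 4-methylbenzenesulfonate | O=CC[C@H](OC(=C)CCc1ccc(OS(=O)(=O)c2ccc(C)cc2)c(OC)c1)c1cc(OC)c(OS(=O)(=O)c2ccc(C)cc2)c(OC)c1 | intermediate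
13 | (2S,4S)-2-{3,5-dimethoxy-4-[(4-methylbenzenesulfonyl)oxy]phenyl}-6-(2-{3-methoxy-4-[(4-methylbenzenesulfonyl)oxy]phenyl}ethyl)-4-[(trifluoroboranuidyl)oxy]-2,3,4,5-tetrahydropyrylium, zwitterion with aryl and O–BF3 cis (same spatial arrangement at C2 and C4 as in 14) | COc1cc(CCC2=[O+][C@H](c3cc(OC)c(OS(=O)(=O)c4ccc(C)cc4)c(OC)c3)C[C@H](O[B-](F)(F)F)C2)ccc1OS(=O)(=O)c1ccc(C)cc1 | intermediate (not isolated)
14 | 4-[(2S,4R,6S)-4-hydroxy-6-(2-{3-methoxy-4-[(4-methylbenzenesulfonyl)oxy]phenyl}ethyl)oxan-2-yl]-2,6-dimethoxyphenyl 4-methylbenzenesulfonate | COc1cc(CC[C@H]2C[C@@H](O)C[C@@H](c3cc(OC)c(OS(=O)(=O)c4ccc(C)cc4)c(OC)c3)O2)ccc1OS(=O)(=O)c1ccc(C)cc1 | intermediate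
15 | (2S,4R,6S)-2-(4-hydroxy-3,5-dimethoxyphenyl)-6-[2-(4-hydroxy-3-methoxyphenyl)ethyl]oxan-4-ol | COc1cc(CC[C@H]2C[C@@H](O)C[C@@H](c3cc(OC)c(O)c(OC)c3)O2)ccc1O | target

**Step count and risks**

Total steps: 11. Longest linear sequence: 10 (steps 1–4 and 6–11; step 5 is a one-step side branch).

Steps most likely to fail:

1. Step 10 (bears "Proposed new method:"). What may go wrong: poor facial selectivity at the aldehyde carbon, so that C4 forms as a mixture; silane reduction of the aldehyde or protonation of the enol ether before ring closure; ionisation of the benzylic C2–O1 bond at the oxocarbenium stage. The fallback uses known chemistry, sets out from homoallylic alcohol 3 and acid 8, and comes back at 14. Acid 8 is reduced with BH3·SMe2 (THF, 0 °C to rt) to 4-(3-hydroxypropyl)-2-methoxyphenyl 4-methylbenzenesulfonate F1. Dess–Martin periodinane oxidises F1 to 2-methoxy-4-(3-oxopropyl)phenyl 4-methylbenzenesulfonate F2. Prins cyclization of 3 with F2 (CF3CO2H, CH2Cl2, 0 °C to rt) should pass through the chair oxocarbenium ion with equatorial capture at C4 and give (2S,4R,6S)-2-{3,5-dimethoxy-4-[(4-methylbenzenesulfonyl)oxy]phenyl}-6-(2-{3-methoxy-4-[(4-methylbenzenesulfonyl)oxy]phenyl}ethyl)oxan-4-yl trifluoroacetate F3. Methanolysis (K2CO3, MeOH, rt) then gives 14. The electron-poor aryl group of 3 should hold back oxonia-Cope scrambling of the stereocentre.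

2. Step 7. What may go wrong: incomplete methylenation of the hindered ester, or hydrolysis and double-bond migration of the acid-labile 2-alkoxyalkene during isolation. The fallback builds the enol ether by ketal opening instead of carbonyl olefination; it sets out from diol 5 and comes back at alcohol 11, so it also replaces steps 4, 6 and 8. Commercial zingerone F4 is tosylated (TsCl, Et3N) to 2-methoxy-4-(3-oxobutyl)phenyl 4-methylbenzenesulfonate F5 and converted (HC(OMe)3, MeOH, TsOH cat.) into 4-(3,3-dimethoxybutyl)-2-methoxyphenyl 4-methylbenzenesulfonate F6. Transketalisation of F6 with 5 (PPTS cat., removal of MeOH) should give the 1,3-dioxane 4-[(4S)-2-(2-{3-methoxy-4-[(4-methylbenzenesulfonyl)oxy]phenyl}ethyl)-2-methyl-1,3-dioxan-4-yl]-2,6-dimethoxyphenyl 4-methylbenzenesulfonate F7 (epimers at the ketal carbon, which is lost again). TMSOTf/iPr2NEt (CH2Cl2, −20 °C) should silylate the less hindered primary oxygen, open the ketal and remove a methyl proton to give 4-[(1S)-1-[(4-{3-methoxy-4-[(4-methylbenzenesulfonyl)oxy]phenyl}but-1-en-2-yl)oxy]-3-[(trimethylsilyl)oxy]propyl]-2,6-dimethoxyphenyl 4-methylbenzenesulfonate F8. K2CO3/MeOH then gives 11. Regiocontrol of the ring opening and of the proton loss is the weak point, which is why this is not the main route.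

3. Step 11. What may go wrong: incomplete hydrolysis of the sulfonate flanked by two methoxy groups, or base-induced opening of the oxane through a quinone methide once the C2 aryl phenoxide is free. The fallback sets out from 14 and comes back at 15: the S–O bonds are cleaved by electron transfer instead of hydrolysis (Mg turnings, MeOH, rt), which avoids hot hydroxide; it makes no new compound (F0).

**Further compounds**

F1 | step 10 | 4-(3-hydroxypropyl)-2-methoxyphenyl 4-methylbenzenesulfonate | COc1cc(CCCO)ccc1OS(=O)(=O)c1ccc(C)cc1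
F2 | step 10 | 2-methoxy-4-(3-oxopropyl)phenyl 4-methylbenzenesulfonate | COc1cc(CCC=O)ccc1OS(=O)(=O)c1ccc(C)cc1
F3 | step 10 | (2S,4R,6S)-2-{3,5-dimethoxy-4-[(4-methylbenzenesulfonyl)oxy]phenyl}-6-(2-{3-methoxy-4-[(4-methylbenzenesulfonyl)oxy]phenyl}ethyl)oxan-4-yl trifluoroacetate | COc1cc(CC[C@H]2C[C@@H](OC(=O)C(F)(F)F)C[C@@H](c3cc(OC)c(OS(=O)(=O)c4ccc(C)cc4)c(OC)c3)O2)ccc1OS(=O)(=O)c1ccc(C)cc1
F4 | step 7 | zingerone, 4-(4-hydroxy-3-methoxyphenyl)butan-2-one (commercial input) | CC(=O)CCc1ccc(O)c(OC)c1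
F5 | step 7 | 2-methoxy-4-(3-oxobutyl)phenyl 4-methylbenzenesulfonate | CC(=O)CCc1ccc(OS(=O)(=O)c2ccc(C)cc2)c(OC)c1
F6 | step 7 | 4-(3,3-dimethoxybutyl)-2-methoxyphenyl 4-methylbenzenesulfonate | COC(C)(OC)CCc1ccc(OS(=O)(=O)c2ccc(C)cc2)c(OC)c1
F7 | step 7 | 4-[(4S)-2-(2-{3-methoxy-4-[(4-methylbenzenesulfonyl)oxy]phenyl}ethyl)-2-methyl-1,3-dioxan-4-yl]-2,6-dimethoxyphenyl 4-methylbenzenesulfonate | CC1(CCc2ccc(OS(=O)(=O)c3ccc(C)cc3)c(OC)c2)OCC[C@@H](c2cc(OC)c(OS(=O)(=O)c3ccc(C)cc3)c(OC)c2)O1
F8 | step 7 | 4-[(1S)-1-[(4-{3-methoxy-4-[(4-methylbenzenesulfonyl)oxy]phenyl}but-1-en-2-yl)oxy]-3-[(trimethylsilyl)oxy]propyl]-2,6-dimethoxyphenyl 4-methylbenzenesulfonate | C[Si](C)(C)OCC[C@H](OC(=C)CCc1ccc(OS(=O)(=O)c2ccc(C)cc2)c(OC)c1)c1cc(OC)c(OS(=O)(=O)c2ccc(C)cc2)c(OC)c1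
F0 | step 11 | none | none
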